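If coupling partner is to finish the starting material in violet and teal, it must do so after the protic impurity has taken its share.

the same everywhere: protic impurity 1.25 mM; free catalyst 0.62 mM
- Wednesday's: starting material 0.013 M; coupling partner 0.030 M; run made earlier
- Tuesday's: starting material 0.050 M; coupling partner 0.030 M; run made earlier
- violet: starting material 0.025 M; coupling partner 0.0300 M; time 50 h
- teal: starting material 0.025 M; coupling partner 0.0300 M; time 30 h

| run | time / h | product / % | starting material / % |
|---|---|---|---|
| Wednesday's | 1.50 | 20.7 | 78.6 |
| Wednesday's | 5.00 | 56.8 | 42.3 |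
| Wednesday's | 8.00 | 76.7 | 23.4 |
| Wednesday's | 12.0 | 90.6 | 9.3 |
| Wednesday's | 20.0 | 99.1 | 2.3 |
| Wednesday's | 25.0 | 100.2 | 1.6 |
| Tuesday's | 1.50 | 8.3 | 92.3 |
| Tuesday's | 5.00 | 21.1 | 79.6 |
| Tuesday's | 8.00 | 30.6 | 69.9 |
| Tuesday's | 12.0 | 38.4 | 62.0 |
| Tuesday's | 20.0 | 47.1 | 51.8 |
| Tuesday's | 25.0 | 50.6 | 49.2 |

(readings scatter by 0.5 percentage points)

1. the flask that ends with the higher amount of product, in percent of the starting material charged, or "neither" when 2 percentage points or less lies between them (violet / teal / neither)
2. final product, as a percentage of the starting material charged, in violet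
3. final product, as a percentage of the starting material charged, in teal

So I carry the partner surplus, the partner charge less the impurity and the starting material: 3.75 mM in teal and violet. Tuesday's flask has −21.3 mM, so partner is its limiting reagent, capping product at 57.5 %; its last reading is 50.6 %.

Each catalyst turn waits for partner, then for starting material. I add the two waits and integrate the rate, with c(partner) = c(starting material) + surplus:

t = ln[c(partner, start)/c(partner)]/ka + ln[c(starting material, start)/c(starting material)]/kb

Tuesday's gap to its cap gives 0.0918 h⁻¹ for ka, and Wednesday's decay gives 0.198 h⁻¹ for kb. Each is read as if the other wait cost nothing.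

Usable partner is 28.7 mM, so my teal curve starts at 1.72 mM h⁻¹. It passes 50.0 % conversion at 9.71 h. The knee follows: the partner term cannot exceed 22.2 h, because the surplus is positive, and the starting-material tail takes over.

90.0 % comes at 28.2 h and 99.0 % at 44.7 h, on the way to a level of the whole charge.

So I expect teal just past the first mark at 30 h, and violet just past the second at 50 h.

The forecast also says violet, with 99.3 % in violet, but it puts teal higher than I do, at 96 %, reasoning that “partner is just sufficient”.

The simulation gives violet: 97.8 % in violet, 91.9 % in teal.

    coupling partner + free catalyst → catalyst intermediate A (k = 3.10 L mol⁻¹ min⁻¹)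
    starting material + catalyst intermediate A ⇌ catalyst intermediate B (K = 23.0 L mol⁻¹, k = 17.0 L mol⁻¹ min⁻¹)
    catalyst intermediate B ⇌ free catalyst + product (K = 0.220 M, k = 1.90 min⁻¹)
    free catalyst → spent catalyst (k = 1.80 × 10⁻⁵ min⁻¹)
    coupling partner + protic impurity → quenched reagent (k = 6.10 L mol⁻¹ min⁻¹)

The two flasks share one recipe, so the gap of 5.9 percentage points comes from the time: with the difference in time taken away, violet gives 91.9 %. The margin is thin, though. At 0.0272 M of partner the surplus is 0.925 mM, and teal's answer has already moved by 5 points.

In a neighbouring flask, teal's recipe with 0.0075 M of partner, the surplus is −18.8 mM, which caps product at 25.0 %. The simulation gives 23.7 %, with 76.2 % of the starting material left.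

(The numbers in the tables are simulated for an exercise; noise was put on by code.)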